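**Retrosynthetic overview**

- Target ⇒ its 13S-acetoxy-14E isomer: a suprafacial 1,3-shift of an acetate from C13 leaves the 13E-allylic 15S-acetate, so the lower-chain oxygen can first sit on C13, next to ring carbon C12.
- 13-Oxygenated enone ⇒ bicyclic siloxane: cyclopentenone ring A fused along C11–C12 to a temporary oxasilolane ring B (C12–C13–O–Si–C11), opened afterwards by fluoride at Si–O and Si–C11.
- Key disconnection of ring A at C9–C10 and C11–C12: nickel-mediated reductive [3+2] union of a silicon-tethered ethyne unit (C10, C11) with the aryl enoate C9(=O)–C8=C12; ring B closes first and ring A directly after it, in the same step.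
- Enabling feature: ring A is a cyclopent-2-enone in which a bare CH=CH (C10=C11) lies between the ketone carbon C9 and the stereocentre C12, the pattern left when an alkyne is inserted between the acyl carbon and the β-carbon of an enoate; the oxygen on C13 holds that alkyne on one face of C12.
- Acyclic precursor ⇒ asymmetric addition of an (E)-heptenylzinc reagent to a 4-oxo-2-alkylbutenoate ⇒ Wittig reaction of an ylide from monomethyl azelate with glyoxal mono(dimethyl acetal).

Key step: step 7

Remark: prostaglandin numbering is used for the atoms (carboxyl carbon C1, ring C8–C12, lower chain C13–C20); monomethyl azelate, 2,2-dimethoxyacetaldehyde, dicyclohexylborane, (−)-MIB and ethynylmagnesium bromide are taken as purchased.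

**Route**

Step 1
Reactants: 1 9-methoxy-9-oxononanoic acid (monomethyl azelate); 2 phenol
Product: 5 phenyl 2-bromo-9-methoxy-9-oxononanoate (racemic), via acid chloride 3 (not isolated), via α-bromo acid chloride 4 (not isolated)
Conditions: SOCl2, 70 °C; NBS, HBr (cat.), 80 °C; then 2, pyridine, CH2Cl2, 0 °C
Reagents that add atoms: N-bromosuccinimide, O=C1CCC(=O)N1Br
Why: Hell–Volhard–Zelinsky-type α-bromination, in which only the acid chloride end enolises so that bromine enters next to it and not next to the methyl ester, followed by esterification with phenol; the new stereocentre is racemic and disappears in step 2.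

Step 2
Reactants: 5 phenyl 2-bromo-9-methoxy-9-oxononanoate
Product: 7 phenyl 9-methoxy-9-oxo-2-(triphenyl-λ5-phosphanylidene)nonanoate, via phosphonium bromide 6 (not isolated)
Conditions: PPh3, toluene, 90 °C; then aq. Na2CO3, CH2Cl2, 0 °C
Reagents that add atoms: triphenylphosphine, c1ccc(cc1)P(c1ccccc1)c1ccccc1
Why: SN2 quaternisation of the phosphine by the α-bromo ester and deprotonation of the acidic salt give the ester-stabilised ylide (preparation of a Wittig reagent), with no stereocentre left.

Step 3
Reactants: 7 phenyl 9-methoxy-9-oxo-2-(triphenyl-λ5-phosphanylidene)nonanoate; 8 2,2-dimethoxyacetaldehyde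
Product: 9 phenyl (2E)-4,4-dimethoxy-2-(7-methoxy-7-oxoheptyl)but-2-enoate
Conditions: toluene, 70 °C
Reagents that add atoms: none
Why: Wittig olefination with an α-alkyl ester-stabilised ylide, which is expected to place the ester trans to the new substituent (E) and so the α-chain cis to the future C13.

Step 4
Reactants: 9 phenyl (2E)-4,4-dimethoxy-2-(7-methoxy-7-oxoheptyl)but-2-enoate
Product: 10 phenyl (2E)-2-(7-methoxy-7-oxoheptyl)-4-oxobut-2-enoate
Conditions: 1 M aq. HCl, THF, 0 °C to rt
Reagents that add atoms: water, O
Why: Acid-catalysed acetal hydrolysis, which the E-enoate and both esters should tolerate in dilute acid; no stereocentre is involved.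

Step 5
Reactants: 10 phenyl (2E)-2-(7-methoxy-7-oxoheptyl)-4-oxobut-2-enoate; 11 hept-1-yne
Product: 14 phenyl (2E,4S,5E)-4-hydroxy-2-(7-methoxy-7-oxoheptyl)undeca-2,5-dienoate, via alkenylborane 12 (not isolated), via alkenylzinc reagent 13 (not isolated)
Conditions: 11, Cy2BH, toluene, 0 °C to rt; Me2Zn, −78 °C; (−)-MIB (5 mol %), then 10, −10 °C; H2O quench
Reagents that add atoms: none
Why: Catalytic asymmetric addition of an (E)-alkenylzinc reagent (syn hydroboration, boron-to-zinc transmetalation with retention of geometry) to the aldehyde under amino-alcohol catalysis; the ligand antipode that delivers the alkenyl group to the Si face of the aldehyde, expected to be (−)-3-exo-morpholinoisoborneol by analogy with its sense on other aldehydes, sets C13 as S, and the zinc reagent should leave both esters untouched.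

Step 6
Reactants: 14 phenyl (2E,4S,5E)-4-hydroxy-2-(7-methoxy-7-oxoheptyl)undeca-2,5-dienoate; 15 dichlorodi(propan-2-yl)silane; 16 ethynylmagnesium bromide
Product: 18 phenyl (2E,4S,5E)-4-{[ethynyldi(propan-2-yl)silyl]oxy}-2-(7-methoxy-7-oxoheptyl)undeca-2,5-dienoate, via chloro(ethynyl)di(propan-2-yl)silane 17 (not isolated)
Conditions: 15, 16 (1.0 equiv), THF, 0 °C to rt; then 14, Et3N, DMAP (cat.), CH2Cl2, rt
Reagents that add atoms: none
Why: Nucleophilic substitution at silicon, first by one acetylide on the hindered dichlorosilane and then by the secondary alcohol under DMAP catalysis (silyl ether formation), with a tertiary amine base chosen so that the phenyl ester is not attacked; the C13–O bond is not touched, so C13 stays S.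

Step 7
Reactants: 18 phenyl (2E,4S,5E)-4-{[ethynyldi(propan-2-yl)silyl]oxy}-2-(7-methoxy-7-oxoheptyl)undeca-2,5-dienoate
Product: 19 methyl 7-[(3S,3aS,4R)-3-[(1E)-hept-1-en-1-yl]-5-oxo-1,1-di(propan-2-yl)-3,3a,4,5-tetrahydro-1H-cyclopenta[c][1,2]oxasilol-4-yl]heptanoate
Conditions: Ni(cod)2 (10 mol %), PBu3 (20 mol %), Et3B (3 equiv), MeOH/THF 1:8, 50 °C, slow addition of 18
Reagents that add atoms: none
Why: Proposed new method: zerovalent nickel couples the tethered alkyne and the s-cis aryl enoate by oxidative cyclisation (C11–C12 bond), methanol protonates the nickel enolate at C8, the alkenylnickel bond at C10 adds to the phenyl ester carbonyl with loss of phenoxide (C9–C10 bond), and Et3B returns nickel to the zerovalent state. The closest known reaction types are the nickel-catalysed reductive [3+2] cycloaddition of aryl enoates with alkynes to cyclopentenones and the intramolecular cyclisation of alkynyl enals to bicyclic cyclopentenols; new here are the temporary silicon tether that makes the alkyne–enoate union intramolecular, the terminal ethynylsilane as the alkyne and the α-alkyl-substituted enoate. Ring B (oxasilolane) closes in the 5-exo mode with respect to both the alkyne and the enoate, at the silicon-bearing alkyne carbon, and ring A (cyclopentenone) closes by 5-exo-trig acyl substitution of the alkenylnickel on the ester. C12 is controlled by the C13 stereocentre: allylic 1,3-strain with the cis α-chain holds the C13–H bond in the enoate plane, so the tethered alkyne can reach only the face of C12 that carries the C13 oxygen, which puts the C8 side of ring A trans to the heptenyl group on ring B; C8 is set by protonation and, being α to the new ketone, should settle in the more stable arrangement trans to the C12–C13 bond. The step needs chemoselectivity for the enoate over the isolated C14=C15 alkene, exo regiochemistry, and acylation ahead of protonation of the alkenylnickel; the electron-poor alkene, the three-atom tether and the phenoxide leaving group held next to C10 should secure them.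

Step 8
Reactants: 19 methyl 7-[(3S,3aS,4R)-3-[(1E)-hept-1-en-1-yl]-5-oxo-1,1-di(propan-2-yl)-3,3a,4,5-tetrahydro-1H-cyclopenta[c][1,2]oxasilol-4-yl]heptanoate
Product: 20 methyl 7-[(1R,2S)-2-[(1S,2E)-1-hydroxyoct-2-en-1-yl]-5-oxocyclopent-3-en-1-yl]heptanoate
Conditions: TBAF (3 equiv), AcOH (3 equiv), THF/DMF, rt to 40 °C
Reagents that add atoms: none
Why: Fluoride cleavage of the Si–O bond and protodesilylation of the oxygen-activated alkenylsilane through a pentacoordinate silicate (proton from AcOH), leaving C10=C11 in place; the AcOH buffer is meant to suppress base-induced enone isomerisation, and no stereocentre is changed.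

Step 9
Reactants: 20 methyl 7-[(1R,2S)-2-[(1S,2E)-1-hydroxyoct-2-en-1-yl]-5-oxocyclopent-3-en-1-yl]heptanoate
Product: 21 7-[(1R,2S)-2-[(1S,2E)-1-hydroxyoct-2-en-1-yl]-5-oxocyclopent-3-en-1-yl]heptanoic acid
Conditions: pig liver esterase, phosphate buffer pH 7.5/acetone 9:1, rt
Reagents that add atoms: water, O
Why: Enzymatic ester hydrolysis at neutral pH, the usual way to free the carboxyl group of base-sensitive prostaglandin esters, so the cyclopentenone and the three stereocentres never meet hydroxide.

Step 10
Reactants: 21 7-[(1R,2S)-2-[(1S,2E)-1-hydroxyoct-2-en-1-yl]-5-oxocyclopent-3-en-1-yl]heptanoic acid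
Product: 23 7-[(1R,2S)-2-[(1S,2E)-1-(acetyloxy)oct-2-en-1-yl]-5-oxocyclopent-3-en-1-yl]heptanoic acid, via mixed anhydride 22 (not isolated)
Conditions: Ac2O (3 equiv), pyridine, CH2Cl2, 0 °C to rt; then H2O/THF, rt
Reagents that add atoms: acetic anhydride, CC(=O)OC(C)=O
Why: O-Acylation of the secondary allylic alcohol with retention at C13 (the C–O bond is not broken), the mixed anhydride at C1 being hydrolysed in the aqueous work-up; pyridine should be too weak a base to eliminate the new acetate through the enone.

Step 11
Reactants: 23 7-[(1R,2S)-2-[(1S,2E)-1-(acetyloxy)oct-2-en-1-yl]-5-oxocyclopent-3-en-1-yl]heptanoic acid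
Product: 24 7-[(1R,2S)-2-[(1E,3S)-3-(acetyloxy)oct-1-en-1-yl]-5-oxocyclopent-3-en-1-yl]heptanoic acid
Conditions: PdCl2(MeCN)2 (10 mol %), THF, rt
Reagents that add atoms: none
Why: Divalent-palladium-catalysed [3,3]-sigmatropic (cyclisation-induced) 1,3-shift of the allylic acetate, in which the acetate carbonyl oxygen attacks C15 of the metal-bound E-alkene through a six-membered acetoxonium chair with the ring substituent equatorial, so that oxygen arrives on the face it leaves (13S becomes 15S) and the new alkene is 13E; the shift is expected to run forward because the acetoxy group leaves the congested carbon next to the ring.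

**Compound list**

1 | 9-methoxy-9-oxononanoic acid (monomethyl azelate) | COC(=O)CCCCCCCC(=O)O | starting material
2 | phenol | Oc1ccccc1 | starting material
3 | methyl 9-chloro-9-oxononanoate | COC(=O)CCCCCCCC(Cl)=O | intermediate
4 | methyl 8-bromo-9-chloro-9-oxononanoate (racemic) | COC(=O)CCCCCCC(Br)C(Cl)=O | intermediate
5 | phenyl 2-bromo-9-methoxy-9-oxononanoate (racemic) | COC(=O)CCCCCCC(Br)C(=O)Oc1ccccc1 | intermediate
6 | (9-methoxy-1,9-dioxo-1-phenoxynonan-2-yl)triphenylphosphonium bromide | COC(=O)CCCCCCC([P+](c1ccccc1)(c1ccccc1)c1ccccc1)C(=O)Oc1ccccc1.[Br-] | intermediate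
7 | phenyl 9-methoxy-9-oxo-2-(triphenyl-λ5-phosphanylidene)nonanoate | COC(=O)CCCCCCC(=P(c1ccccc1)(c1ccccc1)c1ccccc1)C(=O)Oc1ccccc1 | intermediate
8 | 2,2-dimethoxyacetaldehyde | COC(OC)C=O | starting material
9 | phenyl (2E)-4,4-dimethoxy-2-(7-methoxy-7-oxoheptyl)but-2-enoate | COC(=O)CCCCCC/C(=C\C(OC)OC)C(=O)Oc1ccccc1 | intermediate
10 | phenyl (2E)-2-(7-methoxy-7-oxoheptyl)-4-oxobut-2-enoate | COC(=O)CCCCCC/C(=C\C=O)C(=O)Oc1ccccc1 | intermediate
11 | hept-1-yne | CCCCCC#C | starting material
12 | dicyclohexyl[(1E)-hept-1-en-1-yl]borane | CCCCC/C=C/B(C1CCCCC1)C1CCCCC1 | intermediate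
13 | [(1E)-hept-1-en-1-yl](methyl)zinc | CCCCC/C=C/[Zn]C | intermediate
14 | phenyl (2E,4S,5E)-4-hydroxy-2-(7-methoxy-7-oxoheptyl)undeca-2,5-dienoate | CCCCC/C=C/[C@H](O)/C=C(\CCCCCCC(=O)OC)C(=O)Oc1ccccc1 | intermediate
15 | dichlorodi(propan-2-yl)silane | CC(C)[Si](Cl)(Cl)C(C)C | starting material
16 | ethynylmagnesium bromide | C#C[Mg]Br | starting material
17 | chloro(ethynyl)di(propan-2-yl)silane | C#C[Si](Cl)(C(C)C)C(C)C | intermediate
18 | phenyl (2E,4S,5E)-4-{[ethynyldi(propan-2-yl)silyl]oxy}-2-(7-methoxy-7-oxoheptyl)undeca-2,5-dienoate | CCCCC/C=C/[C@H](O[Si](C#C)(C(C)C)C(C)C)/C=C(\CCCCCCC(=O)OC)C(=O)Oc1ccccc1 | intermediate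
19 | methyl 7-[(3S,3aS,4R)-3-[(1E)-hept-1-en-1-yl]-5-oxo-1,1-di(propan-2-yl)-3,3a,4,5-tetrahydro-1H-cyclopenta[c][1,2]oxasilol-4-yl]heptanoate (ring A cyclopentenone fused at C11–C12 to ring B oxasilolane; C8 side and heptenyl trans on ring B) | CCCCC/C=C/[C@@H]1O[Si](C(C)C)(C(C)C)C2=CC(=O)[C@H](CCCCCCC(=O)OC)[C@@H]12 | intermediate
20 | methyl 7-[(1R,2S)-2-[(1S,2E)-1-hydroxyoct-2-en-1-yl]-5-oxocyclopent-3-en-1-yl]heptanoate | CCCCC/C=C/[C@H](O)[C@H]1C=CC(=O)[C@@H]1CCCCCCC(=O)OC | intermediate
21 | 7-[(1R,2S)-2-[(1S,2E)-1-hydroxyoct-2-en-1-yl]-5-oxocyclopent-3-en-1-yl]heptanoic acid | CCCCC/C=C/[C@H](O)[C@H]1C=CC(=O)[C@@H]1CCCCCCC(=O)O | intermediate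
22 | acetic 7-[(1R,2S)-2-[(1S,2E)-1-(acetyloxy)oct-2-en-1-yl]-5-oxocyclopent-3-en-1-yl]heptanoic anhydride | CCCCC/C=C/[C@H](OC(C)=O)[C@H]1C=CC(=O)[C@@H]1CCCCCCC(=O)OC(C)=O | intermediate
23 | 7-[(1R,2S)-2-[(1S,2E)-1-(acetyloxy)oct-2-en-1-yl]-5-oxocyclopent-3-en-1-yl]heptanoic acid | CCCCC/C=C/[C@H](OC(C)=O)[C@H]1C=CC(=O)[C@@H]1CCCCCCC(=O)O | intermediate
24 | 7-[(1R,2S)-2-[(1E,3S)-3-(acetyloxy)oct-1-en-1-yl]-5-oxocyclopent-3-en-1-yl]heptanoic acid | CCCCC[C@@H](/C=C/[C@H]1C=CC(=O)[C@@H]1CCCCCCC(=O)O)OC(C)=O | target

**Step count and risks**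

Total step count: 11. Longest linear sequence: 11 steps (1 to 24).

Steps most likely to fail:

1. Step 7 (proposed new method). What may go wrong: oligomerisation of the terminal alkyne at nickel, protonation of the alkenylnickel before it acylates (stopping after ring B), or bond formation on the wrong face of C12.

2. Step 8. What may go wrong: fluoride acting as a base and moving the ring double bond into conjugation at C8=C12, or incomplete C–Si cleavage at the hindered diisopropylsilyl group. The fallback sets out from 19 and comes back at 20, replacing anionic fluoride activation by an acidic opening followed by metal exchange. HF·pyridine (THF, 0 °C) should open only the Si–O bond to the hydroxy alkenyl fluorosilane F1. AgF (THF/MeOH/H2O, rt, dark) should then cleave the C11–Si bond by silicon-to-silver transmetalation and protonation under neutral conditions, giving 20.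

3. Step 11. What may go wrong: the acetate shift stalling short of completion because the free carboxylic acid binds divalent palladium or the equilibrium is not far enough forward, or ionisation eroding the chirality transfer. The fallback sets out from 20 and comes back at 24, running the shift on the ester and deprotecting afterwards. Acetylation of 20 (Ac2O, pyridine) should give the 13-acetoxy methyl ester F2. PdCl2(MeCN)2 in THF should shift it to the 15-acetoxy-13E methyl ester F3, the substrate class on which this rearrangement is established; unshifted F2 would be separated and resubjected. Enzymatic hydrolysis of both esters (pig liver esterase, pH 7.5 buffer) should give the 15-hydroxy acid F4, and selective O-acetylation (Ac2O, pyridine, aqueous work-up) should give 24.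

**Further compounds**

F1 | step 8 | methyl 7-[(1R,2S)-3-[fluorodi(propan-2-yl)silyl]-2-[(1S,2E)-1-hydroxyoct-2-en-1-yl]-5-oxocyclopent-3-en-1-yl]heptanoate | CCCCC/C=C/[C@H](O)[C@H]1C([Si](F)(C(C)C)C(C)C)=CC(=O)[C@@H]1CCCCCCC(=O)OC
F2 | step 11 | methyl 7-[(1R,2S)-2-[(1S,2E)-1-(acetyloxy)oct-2-en-1-yl]-5-oxocyclopent-3-en-1-yl]heptanoate | CCCCC/C=C/[C@H](OC(C)=O)[C@H]1C=CC(=O)[C@@H]1CCCCCCC(=O)OC
F3 | step 11 | methyl 7-[(1R,2S)-2-[(1E,3S)-3-(acetyloxy)oct-1-en-1-yl]-5-oxocyclopent-3-en-1-yl]heptanoate | CCCCC[C@@H](/C=C/[C@H]1C=CC(=O)[C@@H]1CCCCCCC(=O)OC)OC(C)=O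
F4 | step 11 | 7-[(1R,2S)-2-[(1E,3S)-3-hydroxyoct-1-en-1-yl]-5-oxocyclopent-3-en-1-yl]heptanoic acid | CCCCC[C@@H](/C=C/[C@H]1C=CC(=O)[C@@H]1CCCCCCC(=O)O)O
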